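## Retrosynthetic overview
1. **Feature.** The cyclohexane runs C1 (O-bearing spiro carbon), C2 (CHCH3), C3 (CHOH), C4 (CH2), C5 (CH–CMe2OH), C6 (spiro carbon of the δ-lactone). It is read as a 2-methylcyclohex-2-enone (C1=O, C2=C3) in which C6 is the α-carbon of a β-keto ester and C5 the β-carbon of an enal. C5–C6 (Michael) and C2=C3 (aldol condensation) are cut in one operation.
2. **Cage.** Orthoester C9, ketal C13 and γ-lactone C14 open together to a spiro γ-lactone bearing a CH(CH3)–CH(CO2Me)–CH(OH)–COCH3 chain. C11–C12 is cut by an aldol (methacrolein, then ozonolysis). C8–C10 is cut by a crotonate Michael addition that makes C8 quaternary.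
3. **Side chains.** The spiro γ-lactone comes from a methallyl Barbier addition at C1=O, hydroboration and oxidative lactonisation. CMe2OH comes from MeMgBr on a transient C1–O/C5 bridged lactone. The δ-lactone comes from a last-step oxidative lactonisation of the 1,5-diol derived from the two C6 esters.
4. **C2/C3.** A hydroxyl-directed β-epoxide is opened reductively at C2 while the bridged lactone locks the chair.
5. **Ring order.** Cyclohexane (step 2), two temporary lactones (steps 7 and 9), oxolanone (step 13), then oxane, dioxolane and γ-lactone of the cage (step 17), then δ-lactone (step 19).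

Key step: step 2

**Remark on labels.** C7 is the oxolane CH2, C8 the quaternary C–CH3, C9 the orthoester carbon, C10 CHCH3, C11 CH–C=O, C12 OCH, C13 the ketal C–CH3, and C14 the γ-lactone C=O. β is the cyclohexane face that carries C3–OH. In the target, C2–CH3, C3–OH, C5–CMe2OH, C6–CH2O and C1–O are all β; C7 and the C6–CH2CH2 arm are α.

**Assumption.** C8 is carried as a mixture of epimers between the hydroboration and the enolisation that planarises it.

## Route

Step 1
Reactants: 1 methyl 3-oxopentanoate; 2 methyl acrylate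
Product: 3 dimethyl 2-propanoylpentanedioate (racemic, enolisable)
Conditions: 1 (1.5 equiv), DBU (5 mol %), MeCN, 0 °C to rt
Reagents that add atoms: none
Why: Base-catalysed Michael addition of the acidic CH2 of 1 to the acrylate, with 1 in excess to hold back double addition; the new stereocentre is enolisable and needs no control.

Step 2
Reactants: 3 dimethyl 2-propanoylpentanedioate; 4 ethyl (E)-4-oxobut-2-enoate
Product: 6 triester 2-methylcyclohexenone (5R,6R; C5-CO2Et cis to C6-CO2Me), via Michael adduct aldehyde 5 (not isolated)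
Conditions: (S)-α,α-diphenylprolinol trimethylsilyl ether (20 mol %), PhCO2H (20 mol %), toluene, 0 °C to rt; then p-TsOH·H2O (40 mol %), 60 °C
Reagents that add atoms: none
Why: The amine condenses with 4 to an E, s-trans iminium ion whose CO2Et-bearing carbon (C5, β to the iminium) is attacked by the hydrogen-bonded enol of 3, hydrolysis of the enamine gives aldehyde 5, and acid then enolises the ethyl ketone at its CH2 (C6 has no H left), which adds to the aldehyde and loses water. The closest known reaction type is the diarylprolinol silyl ether catalysed Michael addition of β-keto esters to enals followed by aldol condensation to cyclohexenones. The one ring closes by a 6-(enolendo)-exo-trig aldol that joins C2 to C3, and dehydration leaves C2=C3 conjugated with C1=O. C5 is set by the catalyst, whose CPh2OTMS group covers one face of the iminium ion so that the enol arrives on the open face (5R). C6 is set by the mutual orientation of the partners in a synclinal open transition state, with the enol C=C gauche to the iminium C=C and the flexible propanoate arm anti to CO2Et, so CO2Me ends cis to CO2Et (6R); this is the weaker control element, both antipodes of 3 are funnelled through the enol, and the minor C6 epimer is to be removed by chromatography of 6. Regiochemistry is secured by the substrates, because iminium formation makes the aldehyde and not the ester the controlling acceptor of 4, and 5 has only one enolisable ketone position and one six-membered closure open to it.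

Step 3
Reactants: 6 triester 2-methylcyclohexenone; 7 3-bromo-2-methylprop-1-ene
Product: 8 tertiary allylic alcohol (C1 β-OH, α-CH2C(CH3)=CH2)
Conditions: Zn dust, THF/sat. aq NH4Cl, 0 °C to rt
Reagents that add atoms: none
Why: Zinc Barbier allylation adds 1,2 to enones and ignores esters; C5-CO2Et and C6-CO2Me both stand on the β face, so the allylzinc should reach C1 from the α face of the half-chair with CO2Et equatorial and CO2Me pseudoaxial, giving C7 α and C1–OH β.

Step 4
Reactants: 8 tertiary allylic alcohol
Product: 9 diol diester (C6 arm reduced to CH2CH2CH2OH)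
Conditions: LiBH4 (1.2 equiv), THF, 0 °C
Reagents that add atoms: none
Why: Sterically controlled ester reduction with LiBH4; the CH2CH2CO2Me ester is the only one without α-branching, whereas the C5 ester is flanked by quaternary C6 and the C6 ester sits on it, so limited hydride at 0 °C should stop at this primary alcohol.

Step 5
Reactants: 9 diol diester
Product: 10 primary TBS ether
Conditions: TBSCl, imidazole, DMF, 0 °C to rt
Reagents that add atoms: tert-butyldimethylsilyl chloride, CC(C)(C)[Si](C)(C)Cl
Why: Standard silylation of the only primary alcohol; the hindered tertiary C1–OH does not react with TBSCl/imidazole.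

Step 6
Reactants: 10 primary TBS ether
Product: 11 2β,3β-epoxy alcohol
Conditions: VO(acac)2 (5 mol %), t-BuOOH (decane), CH2Cl2, 0 °C to rt
Reagents that add atoms: tert-butyl hydroperoxide, CC(C)(C)OO
Why: Vanadium-catalysed hydroxyl-directed epoxidation of an allylic alcohol; the C1–O-bound vanadium peroxide delivers oxygen to the ring alkene on the β face, syn to C1–OH, and the merely homoallylic, less substituted methallyl alkene reacts far more slowly.

Step 7
Reactants: 11 2β,3β-epoxy alcohol
Product: 12 epoxy bridged lactone (C1–O–C(=O)–C5, 6-oxabicyclo[3.2.1]octan-7-one core)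
Conditions: LiHMDS (1.05 equiv), THF, −78 °C to rt; AcOH
Reagents that add atoms: none
Why: Alkoxide-driven lactonisation (intramolecular transesterification); C1–O and the C5 carboxyl are 1,3-cis, so a ring flip lets the lithium alkoxide close the γ-lactone, which freezes the chair with C1–O axial and C7 equatorial, and the syn epoxide cannot be opened by this alkoxide because backside attack is impossible.

Step 8
Reactants: 12 epoxy bridged lactone
Product: 13 hydroxy bridged lactone (C2 β-CH3, C3 β-OH)
Conditions: Cp2TiCl2 (20 mol %), Mn, 2,4,6-collidine·HCl, 1,4-cyclohexadiene, THF, rt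
Reagents that add atoms: none
Why: Titanocene(III)-catalysed reductive epoxide opening (Nugent–RajanBabu reagent); homolysis gives the tertiary C2 radical and keeps the β C3–O bond, and in the locked chair the β lobe of the radical is flanked by the axial C–O bonds at C1 and C3, so the hydrogen donor should come from the α face and leave C2–CH3 β (equatorial here), while an acyl shift from C1–O to C3–O would be harmless because both isomers lead to 14.

Step 9
Reactants: 13 hydroxy bridged lactone
Product: 15 cis-fused γ-lactone diol (C6–C(=O)–O–CMe2–C5), via triol methyl ester 14 (not isolated)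
Conditions: MeMgBr (5 equiv), THF, 0 °C to rt; H2O/NH4Cl
Reagents that add atoms: methylmagnesium bromide, C[Mg]Br
Why: Double Grignard addition to the strained lactone builds the dimethyl carbinol and frees C1–OH, while the C6 ester on the fully substituted carbon is too hindered for intermolecular attack and is captured by the new cis tertiary alkoxide (γ-lactonisation aided by the gem-dimethyl effect); no stereocentre changes.

Step 10
Reactants: 15 cis-fused γ-lactone diol
Product: 16 tetraol mono-TBS ether (C6–CH2OH, C5–CMe2OH, C3–OH, C1–OH)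
Conditions: LiAlH4, THF, 0 to 40 °C; Rochelle salt
Reagents that add atoms: none
Why: LiAlH4 reduction of the hindered γ-lactone to the 1,4-diol; the silyl ether and the isolated alkene are inert and no other carbonyl group is present.

Step 11
Reactants: 16 tetraol mono-TBS ether
Product: 17 tetrakis-TBS ether with free C1–OH
Conditions: TBSOTf (3.5 equiv), 2,6-lutidine, CH2Cl2, −40 to 0 °C
Reagents that add atoms: tert-butyldimethylsilyl triflate, CC(C)(C)[Si](C)(C)OS(=O)(=O)C(F)(F)F
Why: Silyl triflate silylation; the primary, the secondary and the open dimethyl-carbinol hydroxyls react, whereas C1–OH, wedged between quaternary C6, C2 and the methallyl CH2, is expected to stay free at low temperature.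

Step 12
Reactants: 17 tetrakis-TBS ether with free C1–OH
Product: 19 primary alcohol (C9–OH/C1–OH 1,4-diol; C8 epimers), via B-alkyl-9-BBN adduct 18 (not isolated)
Conditions: 9-BBN (2 equiv), THF, rt; then H2O2, aq NaOH, 0 °C
Reagents that add atoms: hydrogen peroxide, OO
Why: Brown hydroboration–oxidation of the only alkene left, anti-Markovnikov with 9-BBN; C8 forms as a mixture of epimers, which does not matter because C8 is planarised in step 14.

Step 13
Reactants: 19 primary alcohol (1,4-diol)
Product: 21 spiro α-methyl-γ-butyrolactone (C8 epimers), via γ-lactol 20 (not isolated)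
Conditions: TEMPO (20 mol %), PhI(OAc)2 (2.5 equiv), CH2Cl2, rt
Reagents that add atoms: none
Why: TEMPO/PhI(OAc)2 oxidative lactonisation of a primary/tertiary 1,4-diol; the aldehyde closes to the lactol with C1–OH and is oxidised on to the lactone, with silyl ethers untouched.

Step 14
Reactants: 21 spiro α-methyl-γ-butyrolactone; 22 methyl (E)-but-2-enoate
Product: 24 Michael adduct (8R,10S), via lactone lithium enolate 23 (not isolated)
Conditions: LDA (1.1 equiv), THF, −78 °C; 22 (1.2 equiv), −78 °C; AcOH
Reagents that add atoms: none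
Why: Michael addition of a lactone lithium enolate to an (E)-crotonate; the acceptor should come from the enolate face next to C2–H and away from the C6 arm (8R), and a lithium-bridged closed transition state, with the s-cis ester over the enolate oxygen and C10–H rather than C10–CH3 turned toward the spiro ring, gives 10S.

Step 15
Reactants: 24 Michael adduct; 25 2-methylprop-2-enal (methacrolein)
Product: 27 anti-aldol adduct (11R,12S), via ester lithium enolate 26 (not isolated)
Conditions: LDA (1.2 equiv), THF, −78 °C; 25 (1.5 equiv), −78 °C; AcOH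
Reagents that add atoms: none
Why: Lithium ester-enolate aldol addition; LDA in THF gives the E(O)-enolate, which reacts through a Zimmerman–Traxler chair to the anti aldol (12S) on the enolate face opposite bulky C8 in the A(1,3)-minimised rotamer with C10–H in plane (11R), the lactone has no α-H left, and a transient attack of the aldolate on C9 only anticipates step 17.

Step 16
Reactants: 27 anti-aldol adduct
Product: 29 α-hydroxy methyl ketone, via secondary ozonide 28 (not isolated)
Conditions: O3, CH2Cl2, −78 °C; then Me2S, −78 °C to rt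
Reagents that add atoms: ozone, [O-][O+]=O
Why: Ozonolysis with reductive work-up of the only C=C bond unmasks the C13 methyl ketone without touching C12.

Step 17
Reactants: 29 α-hydroxy methyl ketone
Product: 30 caged orthoester, tetrakis-TBS ether
Conditions: CSA (10 mol %), 4 Å MS, benzene, 50 °C
Reagents that add atoms: none
Why: Proposed new method: a lactone carbonyl has not been tied into an orthoester by an α-ketol and an ester in one acid-catalysed operation, but all three bonds form by reversible carbonyl additions: C12–OH adds to the protonated lactone carbonyl C9 (6-exo-trig, oxane), the new C9–OH adds to the C13 ketone (5-exo-trig, dioxolane), and the C13–OH is acylated by the C14 methyl ester (5-exo-trig, γ-lactone); only this last step expels methanol, which the sieves remove so that the equilibria drain to 30; C9 and C13 can only form with O–C13, O–C12 and C10 on one face of the new γ-lactone, and C11 can epimerise to fit; the closest known reaction types are the acid-catalysed closure of hydroxy esters of polyols to caged orthoesters, pseudo-ester formation from γ-keto acids, and thermodynamic spiroketalisation.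

Step 18
Reactants: 30 caged orthoester, tetrakis-TBS ether
Product: 31 caged tetraol
Conditions: HF·pyridine, pyridine, THF, 0 °C to rt
Reagents that add atoms: none
Why: Fluoride-mediated desilylation removes all four TBS groups, and the rigid cage orthoester and the acylal lactone are expected to tolerate buffered HF·pyridine, which avoids both aqueous acid and basic fluoride.

Step 19
Reactants: 31 caged tetraol
Product: 33 chermebilaene B, via δ-lactol 32 (not isolated)
Conditions: TEMPO (20 mol %), PhI(OAc)2 (2.5 equiv), CH2Cl2, rt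
Reagents that add atoms: none
Why: TEMPO/PhI(OAc)2 oxidative lactonisation of the 1,5-diol; the nitroxyl oxidises primary over secondary and tertiary alcohols and the unhindered CH2CH2CH2OH faster than the neopentyl C6–CH2OH, so the aldehyde forms on the arm, closes to lactol 32 with C6–CH2OH and is oxidised to the δ-lactone with its carbonyl in the right place.

## Compound list
1 | methyl 3-oxopentanoate | CCC(=O)CC(=O)OC | starting material
2 | methyl acrylate | C=CC(=O)OC | starting material
3 | dimethyl 2-propanoylpentanedioate (racemic) | CCC(=O)C(CCC(=O)OC)C(=O)OC | intermediate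
4 | ethyl (E)-4-oxobut-2-enoate | CCOC(=O)/C=C/C=O | starting material
5 | dimethyl (2R)-2-[(2R)-1-ethoxy-1,4-dioxobutan-2-yl]-2-propanoylpentanedioate | CCC(=O)[C@](CCC(=O)OC)(C(=O)OC)[C@@H](CC=O)C(=O)OCC | intermediate
6 | 1-ethyl 2-methyl (1R,2R)-2-(3-methoxy-3-oxopropyl)-4-methyl-3-oxocyclohex-4-ene-1,2-dicarboxylate | CC1=CC[C@@H](C(=O)OCC)[C@@](CCC(=O)OC)(C(=O)OC)C1=O | intermediate
7 | 3-bromo-2-methylprop-1-ene | C=C(C)CBr | starting material
8 | tertiary allylic alcohol, C1 β-OH, α-methallyl, triester | CC1=CC[C@@H](C(=O)OCC)[C@@](CCC(=O)OC)(C(=O)OC)[C@]1(O)CC(C)=C | intermediate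
9 | diol diester, C6 arm = 3-hydroxypropyl | CC1=CC[C@@H](C(=O)OCC)[C@@](CCCO)(C(=O)OC)[C@]1(O)CC(C)=C | intermediate
10 | primary TBS ether of 9 | CC1=CC[C@@H](C(=O)OCC)[C@@](CCCO[Si](C)(C)C(C)(C)C)(C(=O)OC)[C@]1(O)CC(C)=C | intermediate
11 | 2β,3β-epoxy alcohol | C[C@]12O[C@H]1C[C@@H](C(=O)OCC)[C@@](CCCO[Si](C)(C)C(C)(C)C)(C(=O)OC)[C@]2(O)CC(C)=C | intermediate
12 | epoxy bridged lactone (C1–O–CO–C5) | C[C@]12O[C@H]1C[C@H]3C(=O)O[C@]2(CC(C)=C)[C@]3(CCCO[Si](C)(C)C(C)(C)C)C(=O)OC | intermediate
13 | hydroxy bridged lactone, C2 β-CH3, C3 β-OH | C[C@H]1[C@@H](O)C[C@H]2C(=O)O[C@]1(CC(C)=C)[C@]2(CCCO[Si](C)(C)C(C)(C)C)C(=O)OC | intermediate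
14 | triol methyl ester (C5–CMe2OH, C6–CO2Me) | C[C@H]1[C@@H](O)C[C@@H](C(C)(C)O)[C@@](CCCO[Si](C)(C)C(C)(C)C)(C(=O)OC)[C@]1(O)CC(C)=C | intermediate
15 | cis-fused γ-lactone diol (C6–CO–O–CMe2–C5) | C[C@H]1[C@@H](O)C[C@H]2C(C)(C)OC(=O)[C@@]2(CCCO[Si](C)(C)C(C)(C)C)[C@]1(O)CC(C)=C | intermediate
16 | tetraol mono-TBS ether | C[C@H]1[C@@H](O)C[C@@H](C(C)(C)O)[C@@](CCCO[Si](C)(C)C(C)(C)C)(CO)[C@]1(O)CC(C)=C | intermediate
17 | tetrakis-TBS ether, free C1–OH, methallyl | C[C@H]1[C@@H](O[Si](C)(C)C(C)(C)C)C[C@@H](C(C)(C)O[Si](C)(C)C(C)(C)C)[C@@](CCCO[Si](C)(C)C(C)(C)C)(CO[Si](C)(C)C(C)(C)C)[C@]1(O)CC(C)=C | intermediate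
18 | B-alkyl-9-BBN adduct of 17 | C[C@H]1[C@@H](O[Si](C)(C)C(C)(C)C)C[C@@H](C(C)(C)O[Si](C)(C)C(C)(C)C)[C@@](CCCO[Si](C)(C)C(C)(C)C)(CO[Si](C)(C)C(C)(C)C)[C@]1(O)CC(C)CB1C2CCCC1CCC2 | intermediate
19 | primary alcohol, 1,4-diol (C8 epimers) | C[C@H]1[C@@H](O[Si](C)(C)C(C)(C)C)C[C@@H](C(C)(C)O[Si](C)(C)C(C)(C)C)[C@@](CCCO[Si](C)(C)C(C)(C)C)(CO[Si](C)(C)C(C)(C)C)[C@]1(O)CC(C)CO | intermediate
20 | spiro γ-lactol | C[C@H]1[C@@H](O[Si](C)(C)C(C)(C)C)C[C@@H](C(C)(C)O[Si](C)(C)C(C)(C)C)[C@@](CCCO[Si](C)(C)C(C)(C)C)(CO[Si](C)(C)C(C)(C)C)[C@]12CC(C)C(O)O2 | intermediate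
21 | spiro α-methyl-γ-butyrolactone (C8 epimers) | C[C@H]1[C@@H](O[Si](C)(C)C(C)(C)C)C[C@@H](C(C)(C)O[Si](C)(C)C(C)(C)C)[C@@](CCCO[Si](C)(C)C(C)(C)C)(CO[Si](C)(C)C(C)(C)C)[C@]12CC(C)C(=O)O2 | intermediate
22 | methyl (E)-but-2-enoate | C/C=C/C(=O)OC | starting material
23 | lithium enolate of 21 | C[C@H]1[C@@H](O[Si](C)(C)C(C)(C)C)C[C@@H](C(C)(C)O[Si](C)(C)C(C)(C)C)[C@@](CCCO[Si](C)(C)C(C)(C)C)(CO[Si](C)(C)C(C)(C)C)[C@]12CC(C)=C(O[Li])O2 | intermediate
24 | Michael adduct (8R,10S), C8 quaternary, CH(CH3)CH2CO2Me chain | C[C@H]1[C@@H](O[Si](C)(C)C(C)(C)C)C[C@@H](C(C)(C)O[Si](C)(C)C(C)(C)C)[C@@](CCCO[Si](C)(C)C(C)(C)C)(CO[Si](C)(C)C(C)(C)C)[C@]12C[C@](C)([C@@H](C)CC(=O)OC)C(=O)O2 | intermediate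
25 | 2-methylprop-2-enal | C=C(C)C=O | starting material
26 | E(O) lithium enolate of 24 | C[C@H]1[C@@H](O[Si](C)(C)C(C)(C)C)C[C@@H](C(C)(C)O[Si](C)(C)C(C)(C)C)[C@@](CCCO[Si](C)(C)C(C)(C)C)(CO[Si](C)(C)C(C)(C)C)[C@]12C[C@](C)([C@@H](C)/C=C(/O[Li])OC)C(=O)O2 | intermediate
27 | anti-aldol adduct (11R,12S), isopropenyl carbinol | C[C@H]1[C@@H](O[Si](C)(C)C(C)(C)C)C[C@@H](C(C)(C)O[Si](C)(C)C(C)(C)C)[C@@](CCCO[Si](C)(C)C(C)(C)C)(CO[Si](C)(C)C(C)(C)C)[C@]12C[C@](C)([C@@H](C)[C@@H](C(=O)OC)[C@H](O)C(C)=C)C(=O)O2 | intermediate
28 | secondary ozonide of 27 | C[C@H]1[C@@H](O[Si](C)(C)C(C)(C)C)C[C@@H](C(C)(C)O[Si](C)(C)C(C)(C)C)[C@@](CCCO[Si](C)(C)C(C)(C)C)(CO[Si](C)(C)C(C)(C)C)[C@]12C[C@](C)([C@@H](C)[C@@H](C(=O)OC)[C@H](O)C3(C)OCOO3)C(=O)O2 | intermediate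
29 | α-hydroxy methyl ketone | C[C@H]1[C@@H](O[Si](C)(C)C(C)(C)C)C[C@@H](C(C)(C)O[Si](C)(C)C(C)(C)C)[C@@](CCCO[Si](C)(C)C(C)(C)C)(CO[Si](C)(C)C(C)(C)C)[C@]12C[C@](C)([C@@H](C)[C@@H](C(=O)OC)[C@H](O)C(C)=O)C(=O)O2 | intermediate
30 | caged orthoester, tetrakis-TBS ether | C[C@H]1[C@@H](O[Si](C)(C)C(C)(C)C)C[C@@H](C(C)(C)O[Si](C)(C)C(C)(C)C)[C@@](CCCO[Si](C)(C)C(C)(C)C)(CO[Si](C)(C)C(C)(C)C)[C@]12C[C@]1(C)[C@@H](C)[C@H]3C(=O)O[C@@]4(C)O[C@@]1(O[C@@H]34)O2 | intermediate
31 | caged tetraol | C[C@H]1[C@@H](O)C[C@@H](C(C)(C)O)[C@@](CCCO)(CO)[C@]12C[C@]1(C)[C@@H](C)[C@H]3C(=O)O[C@@]4(C)O[C@@]1(O[C@@H]34)O2 | intermediate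
32 | δ-lactol | C[C@H]1[C@@H](O)C[C@@H](C(C)(C)O)[C@]2(CCC(O)OC2)[C@]12C[C@]1(C)[C@@H](C)[C@H]3C(=O)O[C@@]4(C)O[C@@]1(O[C@@H]34)O2 | intermediate
33 | chermebilaene B | C[C@H]1[C@@H](O)C[C@@H](C(C)(C)O)[C@]2(CCC(=O)OC2)[C@]12C[C@]1(C)[C@@H](C)[C@H]3C(=O)O[C@@]4(C)O[C@@]1(O[C@@H]34)O2 | target

Total step count: 19. Longest linear sequence: 19 (from 1).

## Steps most likely to fail

**Step 17 (cage closure).**
- Risk: the chain of reversible additions may rest at open or half-closed hemiketals. Acid-induced loss of water across C11–C12, or retro-aldol cleavage, may also outrun the closure.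
- Fallback, from 29 back to 30: the methyl ester is cleaved under neutral conditions with Me3SnOH (1,2-dichloroethane, 60 °C) to the γ-keto acid F1. Both hydroxyl functions are then silylated (TMSCl, Et3N, CH2Cl2) to the trimethylsilyl ester/ether F2. Catalytic TMSOTf in CH2Cl2 at −78 to −20 °C closes the cage under Noyori-type acetalisation conditions.
- Why it differs: these conditions are known for ketones and for turning lactones into orthoesters with bis-silylated diols. The silicon–oxygen bond that forms makes the closure irreversible, instead of relying on a Brønsted-acid equilibrium.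

**Step 2 (key annulation).**
- Risk: the fully substituted, acyclic nucleophile may add so slowly that uncatalysed addition or self-reaction of 4 competes. The two faces of its enol may also be poorly distinguished, so that C6 forms without control.
- Fallback, from 1 and 4 back to 6: under the same amine catalysis followed by acid, the unsubstituted keto ester 1 gives the cyclohexenone β-keto ester F3, the well-precedented case with only C5 to control. The propanoate arm is added afterwards by base-catalysed Michael addition of the cyclic β-keto ester to 2 (K2CO3, acetone).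
- Why it differs: the acrylate approaches the planar ring enolate from the α face, anti to the neighbouring C5-CO2Et. C6 is therefore made quaternary on the ring under substrate control.

**Step 8 (reductive epoxide opening).**
- Risk: the titanocene may fail to reach the epoxide oxygen on the concave β face. Alternatively, the C2 radical may be reduced further and expel the neighbouring C1 carboxylate, returning an alkene.
- Fallback, from 12 back to 13: MgBr2·OEt2 (Et2O/toluene, 0 °C) opens the epoxide in the trans-diaxial (Fürst–Plattner) sense at the tertiary carbon, giving the bromohydrin F4 (C2 α-Br, C3 β-OH). Bu3SnH with AIBN (benzene, 80 °C) then removes the bromine through the same locked C2 radical.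
- Why it differs: no metal needs to bind on the β face, and hydrogen is again delivered from the α face.

## Further compounds
F1 | step 17 | γ-keto acid from 29 (C14 CO2H, C12–OH, C13 ketone) | C[C@H]1[C@@H](O[Si](C)(C)C(C)(C)C)C[C@@H](C(C)(C)O[Si](C)(C)C(C)(C)C)[C@@](CCCO[Si](C)(C)C(C)(C)C)(CO[Si](C)(C)C(C)(C)C)[C@]12C[C@](C)([C@@H](C)[C@@H](C(=O)O)[C@H](O)C(C)=O)C(=O)O2
F2 | step 17 | trimethylsilyl ester, C12 trimethylsilyl ether of F1 | C[C@H]1[C@@H](O[Si](C)(C)C(C)(C)C)C[C@@H](C(C)(C)O[Si](C)(C)C(C)(C)C)[C@@](CCCO[Si](C)(C)C(C)(C)C)(CO[Si](C)(C)C(C)(C)C)[C@]12C[C@](C)([C@@H](C)[C@@H](C(=O)O[Si](C)(C)C)[C@H](O[Si](C)(C)C)C(C)=O)C(=O)O2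
F3 | step 2 | 1-ethyl 2-methyl (1R)-4-methyl-3-oxocyclohex-4-ene-1,2-dicarboxylate (C6 labile) | CC1=CC[C@@H](C(=O)OCC)C(C(=O)OC)C1=O
F4 | step 8 | bromohydrin bridged lactone (C2 α-Br, β-CH3; C3 β-OH) | C[C@@]1(Br)[C@@H](O)C[C@H]2C(=O)O[C@]1(CC(C)=C)[C@]2(CCCO[Si](C)(C)C(C)(C)C)C(=O)OC
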